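The vessel is closed, stirred and held at constant temperature, with E, Z and G charged together, and the meeting had to say when Q stands highest in a flask at 0.10 M of E, and how high.

| flask | E | Z | G | remark | time |
|---|---|---|---|---|---|
| violet | 0.14 M | 1 equiv | 1 equiv | run made earlier |  |
| green | 0.22 M | 1 equiv | 1 equiv | run made earlier |  |
| flask | 0.10 M | 1.00 equiv | 1.00 equiv |  | 2.0 h |

| run | time / min | Q / % |
|---|---|---|
| violet | 1.33 | 12.9 |
| violet | 3.00 | 18.3 |
| violet | 6.00 | 17.2 |
| violet | 15.0 | 10.5 |
| violet | 30.0 | 3.5 |
| violet | 80.0 | 0 |
| green | 1.33 | 16.3 |
| green | 3.00 | 18.8 |
| green | 6.00 | 16.5 |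
| green | 15.0 | 7.8 |
| green | 30.0 | 2.4 |
| green | 80.0 | 0 |

(standard deviation of a reading: 0.5 percentage points)

- time up to 2.0 h at which Q stands highest
- the amount of Q, in percent of the E charged, at that time

- what was read earlier has a scatter of 0.5 percentage points, one standard deviation

The second chemist reported that the highest readings of Q, 18.3 % in the violet run and 18.8 % in the green, differ by 0.5 percentage points, the size of the scatter, although E differs by a factor of 1.57. She therefore took the height as unmoved by concentration at equal charges, with a mean of 18.6 %. With Z and E charged equally, this is also the part of Z standing as Q. From it she kept 4.39 as S, the split number: the parts of Z standing elsewhere at the top of Q for each part standing as Q, at 1.00 equiv of G. She assumed that those parts grow in step with the G charged, so this flask, with the same equivalents, should again reach 18.6 %.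

The first chemist took up the time. Where the slopes between the violet readings cross zero, he read a top at 4.26 min. Assuming that this time runs inversely with the concentration of E, he put the top of this flask at 0.0995 h.

The forecast, lower in height and later than the meeting's figures, gave 17 % at 0.11 h, holding that “This decay is nearly the same in both runs”.

The flask gives 17.3 % at 0.0933 h.

    E + Z ⇌ Q (K = 19.0 M⁻¹, k = 1.20 M⁻¹ min⁻¹)
    G + Z → X (k = 4.00 M⁻¹ min⁻¹)
    2 E → L (k = 0.00170 M⁻¹ min⁻¹)
    E + Q → J (k = 0.470 M⁻¹ min⁻¹)

Put back into the same definition, this top gives the flask an S of 4.78. In this flask at 0.0347 h, the forward rate at which G uses Z is 2.3 times that at which E uses it, and at 2.00 h the ratio is 0.78. By then Z, the limiting reagent, is down to 0.0562 % of its charge in this flask. For the neighbour flask with 1.70 equiv of G, the S from the meeting gives 11.8 %, and its top stands at 12.1 %.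

The earlier runs and the new flask were generated by integration from invented constants; the scatter is artificial.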